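**Plan**

1. Retrosynthesis: take off C6–Cl (SN2 on the 6-epi alcohol) and the three acetates; cut C4–C5 (Nozaki–Hiyama–Kishi closure of the ten-membered ring) and the C2=C3 enal (cross-metathesis); contract the cyclohexenone (C1, C14, C13, C12, C11, C10) to a cyclopentene by a retro-α-ketol shift of C10 from C11 back to C12.
2. Further cuts: C11–C12 (acyl-anion addition), C9–C10 (aldol), C8–C17 (Reformatsky lactone), C6–C7 (glycolate aldol), C1–C2 (conjugate addition).
3. Enabling feature: the C12 ketone next to the C11 tertiary carbinol bearing Me-20 is an α-ketol. Its isomer is a 1-acetylcyclopent-2-en-1-ol, and only the six-membered ring puts C12=O in conjugation with C13=C14 and relieves ring strain. In the five-membered stage C10 is α to the carbonyl, which is what allows the C9–C10 aldol.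
4. Forward order: cyclopentenone 4 and lactone aldehyde 19 are joined by aldol; C12 is acetylated through an acyl-anion equivalent; ring expansion gives the cyclohexenone; enal formation and NHK close the ten-membered ring; acetylation, desilylation and chloride inversion finish.
5. Stereochemistry: C1 by catalyst control (Cu–NHC conjugate addition); C6/C7 by the Evans auxiliary; C8/C17 by the tethered Reformatsky closure; C9/C10 by an anti-aldol on the face opposite the 1-silylvinyl group; C12 (temporary) by addition anti to C9, relayed to C11 by the stereospecific 1,2-shift; C4 by the macrocyclic NHK transition state; C6–Cl by inversion.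

Key step: step 17

Remark: locants C1–C20 follow briarane numbering of the target (C1 quaternary ring-fusion carbon, C5=C16H2, C7–O–C19 lactone, Me-15 on C1, Me-18 on C17, Me-20 on C11); "as in the target" means the same spatial arrangement; the NHC ligand enantiomer in step 1 is the one that gives (S)-3.

Step 1
Reactants: 1 3-methylcyclopent-2-en-1-one; 2 ethynyltrimethylsilane
Product: 3 (S)-3-methyl-3-[1-(trimethylsilyl)vinyl]cyclopentan-1-one
Conditions: 2, DIBAL-H, hexane/THF, 55 °C; then 1, CuCl2·2H2O (5 mol %), chiral sulfonate NHC–Ag complex (2.5 mol %), THF, −15 °C; H2O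
Reagents that add atoms: none
Why: Cu–NHC-catalysed enantioselective conjugate addition of the α-silylvinylalane (from hydroalumination of 2) to the β-methyl enone should create the quaternary C1 under catalyst control, and the bulky silylvinyl group later differentiates the two faces of C10.

Step 2
Reactants: 3 (S)-3-methyl-3-[1-(trimethylsilyl)vinyl]cyclopentan-1-one
Product: 4 (R)-4-methyl-4-[1-(trimethylsilyl)vinyl]cyclopent-2-en-1-one
Conditions: IBX (2.5 equiv), DMSO/toluene, 70 °C
Reagents that add atoms: none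
Why: IBX α,β-dehydrogenation of the ketone can only engage the C4–C5 side, because the other α-carbon has no β-hydrogen (quaternary neighbour), so a single enone should form without touching the stereocentre.

Step 3
Reactants: 5 (S)-4-benzyl-3-[(benzyloxy)acetyl]oxazolidin-2-one; 6 3-(trimethylsilyl)prop-2-ynal
Product: 7 (S)-4-benzyl-3-[(2S,3R)-2-(benzyloxy)-3-hydroxy-5-(trimethylsilyl)pent-4-ynoyl]oxazolidin-2-one
Conditions: Bu2BOTf, Et3N, CH2Cl2, −78 → 0 °C; 6, −78 → 0 °C; pH 7 buffer, MeOH, H2O2
Reagents that add atoms: none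
Why: Evans syn-glycolate aldol in which the Z-boron enolate reacts through a chair transition state whose face is fixed by the (S)-benzyl auxiliary, setting C7 (S) and C6 (R) in the syn relationship needed for later inversion at C6.

Step 4
Reactants: 7 (S)-4-benzyl-3-[(2S,3R)-2-(benzyloxy)-3-hydroxy-5-(trimethylsilyl)pent-4-ynoyl]oxazolidin-2-one
Product: 8 (2S,3R)-2-(benzyloxy)-3-hydroxy-N-methoxy-N-methyl-5-(trimethylsilyl)pent-4-ynamide
Conditions: MeNH(OMe)·HCl, AlMe3, CH2Cl2, −20 → 0 °C
Reagents that add atoms: N,O-dimethylhydroxylamine hydrochloride CNOC.Cl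
Why: Trimethylaluminium-mediated transamination of the β-hydroxy imide releases the auxiliary and should give the Weinreb amide without disturbing C6 or C7.

Step 5
Reactants: 8 (2S,3R)-2-(benzyloxy)-3-hydroxy-N-methoxy-N-methyl-5-(trimethylsilyl)pent-4-ynamide
Product: 9 (2S,3R)-2-(benzyloxy)-3-[(tert-butyldiphenylsilyl)oxy]-N-methoxy-N-methyl-5-(trimethylsilyl)pent-4-ynamide
Conditions: TBDPSCl, imidazole, DMAP (cat.), DMF, rt
Reagents that add atoms: tert-butyl(chloro)diphenylsilane CC(C)(C)[Si](Cl)(c1ccccc1)c1ccccc1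
Why: Silylation of the propargylic alcohol gives an acid- and base-stable TBDPS ether that carries the C6 oxygen to the last step.

Step 6
Reactants: 9 (2S,3R)-2-(benzyloxy)-3-[(tert-butyldiphenylsilyl)oxy]-N-methoxy-N-methyl-5-(trimethylsilyl)pent-4-ynamide
Product: 10 (2S,3R)-2-(benzyloxy)-3-[(tert-butyldiphenylsilyl)oxy]-N-methoxy-N-methylpent-4-ynamide
Conditions: K2CO3 (cat.), MeOH, 0 °C
Reagents that add atoms: none
Why: Carbonate-catalysed methanolysis cleaves only the C(sp)–Si bond and should free the terminal alkyne.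

Step 7
Reactants: 10 (2S,3R)-2-(benzyloxy)-3-[(tert-butyldiphenylsilyl)oxy]-N-methoxy-N-methylpent-4-ynamide
Product: 11 (2S,3S)-2-(benzyloxy)-3-[(tert-butyldiphenylsilyl)oxy]-4-iodo-N-methoxy-N-methylpent-4-enamide
Conditions: NaI, TMSCl, H2O, MeCN, rt
Reagents that add atoms: sodium iodide [Na+].[I-]
Why: Markovnikov hydroiodination of the terminal alkyne with HI generated in situ should give the 2-iodo-1-alkene (C5=C16) that later serves as the alkenylchromium precursor; no stereocentre is formed.

Step 8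
Reactants: 11 (2S,3S)-2-(benzyloxy)-3-[(tert-butyldiphenylsilyl)oxy]-4-iodo-N-methoxy-N-methylpent-4-enamide; 12 (2-methylprop-1-en-1-yl)magnesium bromide
Product: 13 (5S,6S)-5-(benzyloxy)-6-[(tert-butyldiphenylsilyl)oxy]-7-iodo-2-methylocta-2,7-dien-4-one
Conditions: 12 (1.5 equiv), THF, −20 → 0 °C; 1 M HCl
Reagents that add atoms: none
Why: Weinreb ketone synthesis in which the chelated tetrahedral intermediate stops at the ketone stage; the isobutenyl group is a masked formyl group for C9.

Step 9
Reactants: 13 (5S,6S)-5-(benzyloxy)-6-[(tert-butyldiphenylsilyl)oxy]-7-iodo-2-methylocta-2,7-dien-4-one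
Product: 14 (5S,6S)-6-[(tert-butyldiphenylsilyl)oxy]-5-hydroxy-7-iodo-2-methylocta-2,7-dien-4-one
Conditions: BCl3, CH2Cl2, −78 °C; MeOH
Reagents that add atoms: none
Why: Lewis-acid debenzylation in which BCl3 binds the α-benzyloxy ketone and chloride removes the benzyl group should free the C7 hydroxyl while the silyl ether, enone and alkenyl iodide survive at low temperature.

Step 10
Reactants: 14 (5S,6S)-6-[(tert-butyldiphenylsilyl)oxy]-5-hydroxy-7-iodo-2-methylocta-2,7-dien-4-one; 15 2-bromopropanoyl bromide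
Product: 16 (5S,6S)-6-[(tert-butyldiphenylsilyl)oxy]-7-iodo-2-methyl-4-oxoocta-2,7-dien-5-yl 2-bromopropanoate (both C–Br epimers)
Conditions: 15, pyridine, CH2Cl2, −30 °C
Reagents that add atoms: none
Why: Acylation of the only free hydroxyl with the acyl bromide gives the Reformatsky precursor; the C–Br centre is inconsequential because it becomes an enolate.

Step 11
Reactants: 16 (5S,6S)-6-[(tert-butyldiphenylsilyl)oxy]-7-iodo-2-methyl-4-oxoocta-2,7-dien-5-yl 2-bromopropanoate
Product: 17 (3R,4S,5S)-5-[(1S)-1-[(tert-butyldiphenylsilyl)oxy]-2-iodoprop-2-en-1-yl]-4-hydroxy-3-methyl-4-(2-methylprop-1-en-1-yl)dihydrofuran-2(3H)-one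
Conditions: SmI2 (2.2 equiv), THF, −78 °C; aq. NH4Cl
Reagents that add atoms: none
Why: SmI2-mediated intramolecular Reformatsky reaction (5-exo addition of the samarium enolate to the ketone through the C7–O tether) should attack the carbonyl face that keeps C7–H rather than the C6 chain next to the isobutenyl group, placing C8–OH cis to C6, and the C17 methyl takes (or can be equilibrated with DBU to) the position trans to the bulky carbon substituent on C8.

Step 12
Reactants: 17 (3R,4S,5S)-5-[(1S)-1-[(tert-butyldiphenylsilyl)oxy]-2-iodoprop-2-en-1-yl]-4-hydroxy-3-methyl-4-(2-methylprop-1-en-1-yl)dihydrofuran-2(3H)-one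
Product: 18 4-O-trimethylsilyl ether of 17
Conditions: TMSOTf, 2,6-lutidine, CH2Cl2, −78 °C
Reagents that add atoms: trimethylsilyl triflate C[Si](C)(C)OS(=O)(=O)C(F)(F)F
Why: Silylation of the hindered tertiary alcohol with the silyl triflate masks C8–OH for the enolate step and prevents retro-aldol opening of the β-hydroxy lactone.

Step 13
Reactants: 18 4-O-trimethylsilyl ether of 17
Product: 19 (2S,3S,4R)-2-[(1S)-1-[(tert-butyldiphenylsilyl)oxy]-2-iodoprop-2-en-1-yl]-4-methyl-5-oxo-3-[(trimethylsilyl)oxy]tetrahydrofuran-3-carbaldehyde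
Conditions: O3, pyridine, CH2Cl2, −78 °C (indicator end point); PPh3
Reagents that add atoms: ozone [O-][O+]=O
Why: Ozonolysis should cleave the electron-rich trisubstituted isobutenyl alkene much faster than the iodine-deactivated 1,1-disubstituted alkene, unveiling the non-enolisable C9 aldehyde.

Step 14
Reactants: 4 (R)-4-methyl-4-[1-(trimethylsilyl)vinyl]cyclopent-2-en-1-one; 19 lactone aldehyde
Product: 20 cyclopentenone–lactone anti-aldol adduct (9-OH; 8-OTMS; 6-OTBDPS)
Conditions: LDA, THF, −78 °C; 19, −78 °C; AcOH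
Reagents that add atoms: none
Why: Aldol addition of the kinetic α′-lithium enolate (the only enolisable position) through a Zimmerman–Traxler chair, in which the E(O)-enolate gives the 9,10-anti adduct and the aldehyde approaches C10 anti to the bulky 1-silylvinyl group, i.e. cis to Me-15.

Step 15
Reactants: 20 cyclopentenone–lactone anti-aldol adduct
Product: 21 8,9-O-isopropylidene cyclopentenone
Conditions: Me2C(OMe)2, CSA (cat.), CH2Cl2, 0 °C → rt
Reagents that add atoms: 2,2-dimethoxypropane COC(C)(C)OC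
Why: Acid-catalysed transketalisation removes the labile tertiary TMS ether and traps the 8,9-diol as an acetonide, a base-stable group that cannot migrate to a neighbouring alkoxide in the key step.

Step 16
Reactants: 21 8,9-O-isopropylidene cyclopentenone; 22 ethyl vinyl ether
Product: 24 1-acetylcyclopent-2-en-1-ol α-ketol (C12–OH cis to C9), via 1-ethoxyvinyl carbinol 23 (not isolated)
Conditions: 22, t-BuLi, THF, −78 → 0 °C; CeCl3, −78 °C; 21, −78 °C; 0.1 M aq. oxalic acid, 0 °C
Reagents that add atoms: water O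
Why: Organocerium 1,2-addition of the acyl-anion equivalent 1-ethoxyvinyl to the enone carbonyl (ketone reacting far faster than the hindered lactone at −78 °C) should occur anti to the C10 substituent, setting C12–OH cis to C9, and mild acid hydrolysis of the enol ether unmasks the methyl ketone.

Step 17
Reactants: 24 1-acetylcyclopent-2-en-1-ol α-ketol
Product: 25 ring-expanded 6-hydroxy-6-methylcyclohex-2-en-1-one (11-OH; Me-20 cis to Me-15)
Conditions: KH (1.1 equiv), 18-crown-6, THF, −20 → 0 °C; AcOH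
Reagents that add atoms: none
Why: The potassium alkoxide at C12 triggers an α-ketol (acyloin) rearrangement in which the C10–C12 σ bond shifts 1,2 to the acetyl carbonyl carbon C11 while C12 becomes the ketone, so that C11 is inserted between C12 and C10. The closest known reaction type is the base-promoted D-homoannulation of 17-hydroxy-20-keto steroids (1-acylcycloalkanol to 2-hydroxy-2-methylcycloalkanone). No ring is closed by cyclisation; the cyclopentene is enlarged to the cyclohexenone by a suprafacial 1,2-alkyl shift with retention at C10. C11 is set by the face of the acetyl carbonyl that C10 attacks: with the non-chelating K+/18-crown-6 counter-ion the carbonyl oxygen sits anti to the alkoxide (transoid, also the less hindered rotamer with the methyl pointing outward), so the new C11 oxygen ends up on the face opposite the old C12–OH, trans to C9, with Me-20 cis to Me-15. The step needs C10 and not the vinyl carbon C13 to migrate; C10 migration is the one that brings the new C12=O into conjugation with C13=C14, and since the rearrangement is reversible the conjugated, less strained six-membered α-ketol is the sink.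

Step 18
Reactants: 25 ring-expanded 6-hydroxy-6-methylcyclohex-2-en-1-one
Product: 26 C1-vinyl cyclohexenone 8,9,11-triol (6-OTBDPS)
Conditions: TFA/CH2Cl2/H2O (20:80:1), 0 °C → rt
Reagents that add atoms: none
Why: Protodesilylation by ipso-protonation of the vinylsilane (β-silyl cation) removes the silyl group, and the aqueous acid also hydrolyses the acetonide, while the TBDPS ether, lactone, enone and alkenyl iodide are acid-stable.

Step 19
Reactants: 26 C1-vinyl cyclohexenone 8,9,11-triol; 27 (E)-but-2-enal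
Product: 28 (E)-enal (C2=C3–C4HO)
Conditions: 27 (10 equiv), Hoveyda–Grubbs II (10 mol %), CH2Cl2, 40 °C
Reagents that add atoms: none
Why: Olefin cross-metathesis between the hindered vinyl group and excess crotonaldehyde should give the E-enal, the conjugated ring alkene and the iodoalkene being poor metathesis partners.

Step 20
Reactants: 28 (E)-enal
Product: 29 ten-membered carbocycle 4,8,9,11-tetraol (6-OTBDPS)
Conditions: CrCl2 (10 equiv), NiCl2 (10 mol %), DMSO/THF, 0.002 M, rt
Reagents that add atoms: none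
Why: Nozaki–Hiyama–Kishi reaction in which the alkenylchromium species formed from the C5–I bond adds 1,2 to the enal aldehyde (10-exo-trig) to close the ten-membered ring; C4 is set by attack on the exposed face of the s-trans enal in the macrocyclic transition state, expected to give the 4S alcohol.

Step 21
Reactants: 29 ten-membered carbocycle 4,8,9,11-tetraol
Product: 30 4,9,11-triacetate (8-OH free; 6-OTBDPS)
Conditions: Ac2O, Et3N, DMAP, CH2Cl2, rt
Reagents that add atoms: acetic anhydride CC(=O)OC(C)=O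
Why: DMAP-catalysed acylation should acetylate the allylic C4, the secondary C9 and the tertiary α-keto C11 hydroxyls, while the C8 tertiary hydroxyl, flanked by three branched carbons, should remain free.

Step 22
Reactants: 30 4,9,11-triacetate
Product: 31 6-epi-alcohol (6-OH in place of Cl, inverted)
Conditions: HF·pyridine, pyridine, THF, 0 °C → rt
Reagents that add atoms: none
Why: Buffered fluoride cleavage of the TBDPS ether should leave the acetates, the lactone and the enone intact.

Step 23
Reactants: 31 6-epi-alcohol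
Product: 32 CNP0159278.2
Conditions: PPh3, Cl3CC(O)CCl3, CH2Cl2, 0 °C
Reagents that add atoms: hexachloroacetone O=C(C(Cl)(Cl)Cl)C(Cl)(Cl)Cl
Why: Appel-type chlorination in which the alkoxyphosphonium ion of the allylic alcohol is displaced by chloride in SN2 fashion with inversion, a reagent pair known to give little allylic transposition, should deliver the 6S chloride.

**Compound list**

1 | 3-methylcyclopent-2-en-1-one | CC1=CC(=O)CC1 | starting material
2 | ethynyltrimethylsilane | C#C[Si](C)(C)C | starting material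
3 | (S)-3-methyl-3-[1-(trimethylsilyl)vinyl]cyclopentan-1-one | C=C([Si](C)(C)C)[C@@]1(C)CCC(=O)C1 | intermediate
4 | (R)-4-methyl-4-[1-(trimethylsilyl)vinyl]cyclopent-2-en-1-one | C=C([Si](C)(C)C)[C@@]1(C)C=CC(=O)C1 | intermediate
5 | (S)-4-benzyl-3-[(benzyloxy)acetyl]oxazolidin-2-one | O=C(COCc1ccccc1)N1[C@@H](Cc2ccccc2)COC1=O | starting material
6 | 3-(trimethylsilyl)prop-2-ynal | O=CC#C[Si](C)(C)C | starting material
7 | (S)-4-benzyl-3-[(2S,3R)-2-(benzyloxy)-3-hydroxy-5-(trimethylsilyl)pent-4-ynoyl]oxazolidin-2-one | O=C([C@@H](OCc1ccccc1)[C@H](O)C#C[Si](C)(C)C)N1[C@@H](Cc2ccccc2)COC1=O | intermediate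
8 | (2S,3R)-2-(benzyloxy)-3-hydroxy-N-methoxy-N-methyl-5-(trimethylsilyl)pent-4-ynamide | CON(C)C(=O)[C@@H](OCc1ccccc1)[C@H](O)C#C[Si](C)(C)C | intermediate
9 | (2S,3R)-2-(benzyloxy)-3-[(tert-butyldiphenylsilyl)oxy]-N-methoxy-N-methyl-5-(trimethylsilyl)pent-4-ynamide | CON(C)C(=O)[C@@H](OCc1ccccc1)[C@H](O[Si](c1ccccc1)(c1ccccc1)C(C)(C)C)C#C[Si](C)(C)C | intermediate
10 | (2S,3R)-2-(benzyloxy)-3-[(tert-butyldiphenylsilyl)oxy]-N-methoxy-N-methylpent-4-ynamide | CON(C)C(=O)[C@@H](OCc1ccccc1)[C@H](O[Si](c1ccccc1)(c1ccccc1)C(C)(C)C)C#C | intermediate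
11 | (2S,3S)-2-(benzyloxy)-3-[(tert-butyldiphenylsilyl)oxy]-4-iodo-N-methoxy-N-methylpent-4-enamide | CON(C)C(=O)[C@@H](OCc1ccccc1)[C@H](O[Si](c1ccccc1)(c1ccccc1)C(C)(C)C)C(I)=C | intermediate
12 | (2-methylprop-1-en-1-yl)magnesium bromide | CC(C)=C[Mg]Br | starting material
13 | (5S,6S)-5-(benzyloxy)-6-[(tert-butyldiphenylsilyl)oxy]-7-iodo-2-methylocta-2,7-dien-4-one | CC(C)=CC(=O)[C@@H](OCc1ccccc1)[C@H](O[Si](c1ccccc1)(c1ccccc1)C(C)(C)C)C(I)=C | intermediate
14 | (5S,6S)-6-[(tert-butyldiphenylsilyl)oxy]-5-hydroxy-7-iodo-2-methylocta-2,7-dien-4-one | CC(C)=CC(=O)[C@@H](O)[C@H](O[Si](c1ccccc1)(c1ccccc1)C(C)(C)C)C(I)=C | intermediate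
15 | 2-bromopropanoyl bromide (racemic) | CC(Br)C(=O)Br | starting material
16 | (5S,6S)-6-[(tert-butyldiphenylsilyl)oxy]-7-iodo-2-methyl-4-oxoocta-2,7-dien-5-yl 2-bromopropanoate (both C–Br epimers) | CC(C)=CC(=O)[C@@H](OC(=O)C(C)Br)[C@H](O[Si](c1ccccc1)(c1ccccc1)C(C)(C)C)C(I)=C | intermediate
17 | (3R,4S,5S)-5-[(1S)-1-[(tert-butyldiphenylsilyl)oxy]-2-iodoprop-2-en-1-yl]-4-hydroxy-3-methyl-4-(2-methylprop-1-en-1-yl)dihydrofuran-2(3H)-one | CC(C)=C[C@]1(O)[C@@H](C)C(=O)O[C@H]1[C@H](O[Si](c1ccccc1)(c1ccccc1)C(C)(C)C)C(I)=C | intermediate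
18 | 4-O-trimethylsilyl ether of 17 | CC(C)=C[C@]1(O[Si](C)(C)C)[C@@H](C)C(=O)O[C@H]1[C@H](O[Si](c1ccccc1)(c1ccccc1)C(C)(C)C)C(I)=C | intermediate
19 | (2S,3S,4R)-2-[(1S)-1-[(tert-butyldiphenylsilyl)oxy]-2-iodoprop-2-en-1-yl]-4-methyl-5-oxo-3-[(trimethylsilyl)oxy]tetrahydrofuran-3-carbaldehyde | O=C[C@]1(O[Si](C)(C)C)[C@@H](C)C(=O)O[C@H]1[C@H](O[Si](c1ccccc1)(c1ccccc1)C(C)(C)C)C(I)=C | intermediate
20 | cyclopentenone–lactone anti-aldol adduct: enone 4 bonded at C10 to C9H(OH) of the lactone (8-OTMS, 6-OTBDPS); C1, C7, C8, C9, C10, C17 as in the target, C6 inverted | C=C([Si](C)(C)C)[C@@]1(C)C=CC(=O)[C@@H]1[C@@H](O)[C@]1(O[Si](C)(C)C)[C@@H](C)C(=O)O[C@H]1[C@H](O[Si](c1ccccc1)(c1ccccc1)C(C)(C)C)C(I)=C | intermediate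
21 | 8,9-O-isopropylidene derivative of the aldol adduct (cyclopentenone) | C=C([Si](C)(C)C)[C@@]1(C)C=CC(=O)[C@@H]1[C@H]2OC(C)(C)O[C@]23[C@@H](C)C(=O)O[C@H]3[C@H](O[Si](c1ccccc1)(c1ccccc1)C(C)(C)C)C(I)=C | intermediate
22 | ethyl vinyl ether | C=COCC | starting material
23 | 1-ethoxyvinyl carbinol at C12 (OH cis to C9) | C=C([Si](C)(C)C)[C@@]1(C)C=C[C@@](O)(C(=C)OCC)[C@@H]1[C@H]2OC(C)(C)O[C@]23[C@@H](C)C(=O)O[C@H]3[C@H](O[Si](c1ccccc1)(c1ccccc1)C(C)(C)C)C(I)=C | intermediate (not isolated)
24 | 1-acetylcyclopent-2-en-1-ol α-ketol (C12–OH cis to C9, acetyl cis to H-10) | C=C([Si](C)(C)C)[C@@]1(C)C=C[C@@](O)(C(C)=O)[C@@H]1[C@H]2OC(C)(C)O[C@]23[C@@H](C)C(=O)O[C@H]3[C@H](O[Si](c1ccccc1)(c1ccccc1)C(C)(C)C)C(I)=C | intermediate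
25 | ring-expanded 6-hydroxy-6-methylcyclohex-2-en-1-one (11-OH trans to C9, Me-20 cis to Me-15; 8,9-acetonide) | C=C([Si](C)(C)C)[C@@]1(C)C=CC(=O)[C@@](C)(O)[C@@H]1[C@H]2OC(C)(C)O[C@]23[C@@H](C)C(=O)O[C@H]3[C@H](O[Si](c1ccccc1)(c1ccccc1)C(C)(C)C)C(I)=C | intermediate
26 | C1-vinyl cyclohexenone 8,9,11-triol (6-OTBDPS) | C=C[C@@]1(C)C=CC(=O)[C@@](C)(O)[C@@H]1[C@@H](O)[C@]1(O)[C@@H](C)C(=O)O[C@H]1[C@H](O[Si](c1ccccc1)(c1ccccc1)C(C)(C)C)C(I)=C | intermediate
27 | (E)-but-2-enal (crotonaldehyde) | C/C=C/C=O | starting material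
28 | (E)-enal: C1–CH=CH–CHO derivative of 26 | O=C/C=C/[C@@]1(C)C=CC(=O)[C@@](C)(O)[C@@H]1[C@@H](O)[C@]1(O)[C@@H](C)C(=O)O[C@H]1[C@H](O[Si](c1ccccc1)(c1ccccc1)C(C)(C)C)C(I)=C | intermediate
29 | ten-membered carbocycle: 4,8,9,11-tetraol, 6-OTBDPS (4S; other centres as in the target, C6 inverted) | C=C1[C@@H](O)/C=C/[C@@]2(C)C=CC(=O)[C@@](C)(O)[C@@H]2[C@@H](O)[C@]2(O)[C@@H](C)C(=O)O[C@H]2[C@@H]1O[Si](c1ccccc1)(c1ccccc1)C(C)(C)C | intermediate
30 | 4,9,11-triacetate of 29 (8-OH free) | C=C1[C@@H](OC(C)=O)/C=C/[C@@]2(C)C=CC(=O)[C@@](C)(OC(C)=O)[C@@H]2[C@@H](OC(C)=O)[C@]2(O)[C@@H](C)C(=O)O[C@H]2[C@@H]1O[Si](c1ccccc1)(c1ccccc1)C(C)(C)C | intermediate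
31 | 6-epi-alcohol: target with OH in place of Cl and inverted C6 | C=C1[C@@H](OC(C)=O)/C=C/[C@@]2(C)C=CC(=O)[C@@](C)(OC(C)=O)[C@@H]2[C@@H](OC(C)=O)[C@]2(O)[C@@H](C)C(=O)O[C@H]2[C@@H]1O | intermediate
32 | CNP0159278.2, (1S,4S,6S,7R,8R,9R,10S,11S,17R)-4,9,11-triacetoxy-6-chloro-8-hydroxy-12-oxobriara-2(E),5(16),13-trien-19,7-olide | C=C1[C@@H](OC(C)=O)/C=C/[C@@]2(C)C=CC(=O)[C@@](C)(OC(C)=O)[C@@H]2[C@@H](OC(C)=O)[C@]2(O)[C@@H](C)C(=O)O[C@H]2[C@H]1Cl | target

**Step count**

Total: 23 steps. Longest linear sequence: 21 steps (steps 3–13, then 14–23).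

**Steps most likely to fail**

Step 17 (α-ketol rearrangement). The alkoxide may rearrange through a metal-bridged (cisoid) conformer, or the vinyl carbon C13 may migrate first and the product then equilibrate, so that the face of the acetyl carbonyl attacked by C10 is not controlled and C11 forms with eroded or wrong configuration. The fallback sets out from 21 and returns at 25. Wittig ethylidenation of the C12 ketone (EtPPh3Br, KOtBu, THF) should give the exocyclic ethylidene diene F1. Osmium tetroxide/NMO should dihydroxylate the electron-rich exocyclic alkene from the face opposite the C10 substituent to give the 11,12-diol F2. Dess–Martin oxidation of the secondary carbinol should give the C12-epimeric α-ketol F3 (hydroxyl cis to H-10, acetyl cis to C9). In this epimer a chelation-controlled rearrangement (Al(OtBu)3 or BF3·OEt2, toluene), in which both oxygens sit on one face of a five-membered chelate, puts the new C11–OH on the face of the old C12–OH and should give 25.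

Step 20 (NHK ring closure). Two macrocyclic conformers of the enal of similar energy may lead to low facial selectivity at C4 during ring closure. The fallback sets out from 29 obtained as a C4 epimer mixture and returns at 29. MnO2 should oxidise the doubly allylic C4 alcohol selectively to the cross-conjugated dienone F5. A CBS reduction (oxazaborolidine enantiomer matched to the 4S alcohol, catecholborane, −78 °C) should then set C4 under reagent control; the hindered C12 enone next to the quaternary C11 carbinol is expected to react more slowly.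

Step 19 (cross-metathesis). The vinyl group on the quaternary C1 may fail to engage the ruthenium alkylidene, so that only crotonaldehyde self-metathesis and catalyst decay take place. The fallback sets out from 26 and returns at 28. Ozonolysis (O3, CH2Cl2/MeOH, −78 °C; PPh3) of the only alkene that is neither conjugated nor halogen-deactivated should give the C2 aldehyde F4. A Wittig reaction with (triphenylphosphoranylidene)acetaldehyde (toluene, 80 °C) should then give the E-enal 28.

**Further compounds**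

F1 | step 17 | exocyclic ethylidene diene (C12=C11H–CH3, E/Z mixture) from 21 | C=C([Si](C)(C)C)[C@@]1(C)C=CC(=CC)[C@@H]1[C@H]2OC(C)(C)O[C@]23[C@@H](C)C(=O)O[C@H]3[C@H](O[Si](c1ccccc1)(c1ccccc1)C(C)(C)C)C(I)=C
F2 | step 17 | 11,12-diol (C12–OH cis to H-10; C11 epimers) | C=C([Si](C)(C)C)[C@@]1(C)C=C[C@](O)(C(C)O)[C@@H]1[C@H]2OC(C)(C)O[C@]23[C@@H](C)C(=O)O[C@H]3[C@H](O[Si](c1ccccc1)(c1ccccc1)C(C)(C)C)C(I)=C
F3 | step 17 | C12-epimeric α-ketol (C12–OH cis to H-10, acetyl cis to C9) | C=C([Si](C)(C)C)[C@@]1(C)C=C[C@](O)(C(C)=O)[C@@H]1[C@H]2OC(C)(C)O[C@]23[C@@H](C)C(=O)O[C@H]3[C@H](O[Si](c1ccccc1)(c1ccccc1)C(C)(C)C)C(I)=C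
F4 | step 19 | C2 aldehyde (C1–CHO) from 26 | O=C[C@@]1(C)C=CC(=O)[C@@](C)(O)[C@@H]1[C@@H](O)[C@]1(O)[C@@H](C)C(=O)O[C@H]1[C@H](O[Si](c1ccccc1)(c1ccccc1)C(C)(C)C)C(I)=C
F5 | step 20 | C4 ketone (cross-conjugated dienone) of macrocycle 29 | C=C1C(=O)/C=C/[C@@]2(C)C=CC(=O)[C@@](C)(O)[C@@H]2[C@@H](O)[C@]2(O)[C@@H](C)C(=O)O[C@H]2[C@@H]1O[Si](c1ccccc1)(c1ccccc1)C(C)(C)C
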